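**Plan**

1. Retrosynthetic cuts, from the target backwards: the aryl O–Si bond; the C5–prenyl bond (retro-Claisen to a C4 O-(1,1-dimethylallyl) ether, the semi-reduced form of an O-(1,1-dimethylpropargyl) ether); C3–CHO back to C3–CH2NO2; the furan back to its 2,3-dihydro form; then O1–C2 and C2–C3 together.
2. Enabling feature: furan C2 is bonded only to the B-ring aryl group, O1 and C3, so it can be supplied as a single benzylic carbon (a sulfonium ylide). C3 and the formyl carbon are the two alkene carbons of a 2-hydroxy-β-nitrostyrene built on ring A, with nitro marking the future CHO.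
3. Forward, ring A: the trihydroxybenzaldehyde is 4-O-methylated, one of its two equivalent ortho hydroxyls is capped as the tertiary propargyl ether (future C4–O and latent prenyl source, leaving exactly one phenol), and Henry condensation gives the nitrostyrene. Ring B: the aldehyde is silylated, reduced and converted into the benzyl dimethylsulfonium salt.
4. The [4+1] annulation closes the only new ring (the dihydrofuran); DDQ aromatises it, a Nef reaction unveils the aldehyde, and Lindlar reduction, Claisen shift to C5 and desilylation finish the route.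
5. Stereochemistry: the target has no stereocentre. The two centres made in the annulation (trans, racemic) are erased on aromatisation, and the E-nitroalkene geometry is thermodynamic and is consumed.

Key step: step 7

Remark: Ebenfuran IV is achiral, so the single-enantiomer requirement is met by the compound as such and no asymmetric step is planned; 3-chloro-3-methylbut-1-yne (the commercial chloride of 2-methylbut-3-yn-2-ol) is taken as the source of the five-carbon unit.

**Route**

Step 1
Reactants: 1 2,4,6-trihydroxybenzaldehyde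
Product: 2 2,6-dihydroxy-4-methoxybenzaldehyde
Conditions: MeI (1.0 equiv), K2CO3 (1.0 equiv), acetone, rt
Reagents that add atoms: iodomethane, CI
Why: Williamson ether synthesis under stoichiometric control: the 4-OH is para to the formyl group and free of the hydrogen bond that ties an ortho hydroxyl to the carbonyl oxygen, so it is the most acidic and most nucleophilic site and should be methylated in preference to the 2- and 6-OH.

Step 2
Reactants: 2 2,6-dihydroxy-4-methoxybenzaldehyde; 3 3-chloro-3-methylbut-1-yne
Product: 4 2-hydroxy-4-methoxy-6-[(2-methylbut-3-yn-2-yl)oxy]benzaldehyde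
Conditions: CuCl2·2H2O (1 mol %), DBU (1.2 equiv), MeCN, 0 °C
Reagents that add atoms: none
Why: Copper-catalysed propargylic substitution (copper acetylide/allenylidene attacked by the phenoxide) is the usual way to aryl 1,1-dimethylpropargyl ethers; the two hydroxyls of 2 are equivalent, and once one is etherified the other is locked in a hydrogen bond to the aldehyde, which should hold the reaction at the mono-ether.

Step 3
Reactants: 4 2-hydroxy-4-methoxy-6-[(2-methylbut-3-yn-2-yl)oxy]benzaldehyde; 5 nitromethane
Product: 7 5-methoxy-3-[(2-methylbut-3-yn-2-yl)oxy]-2-[(E)-2-nitroethenyl]phenol, via nitro alcohol 6 (not isolated)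
Conditions: NH4OAc (0.3 equiv), MeNO2 (solvent), 80 °C
Reagents that add atoms: none
Why: Henry (nitroaldol) reaction followed by dehydration of nitro alcohol 6 under the ammonium acetate conditions gives the conjugated nitroalkene as its thermodynamic E isomer, at a temperature well below that needed for propargyl Claisen/chromene cyclisation of the tertiary ether.

Step 4
Reactants: 8 4-hydroxy-2-methoxybenzaldehyde
Product: 9 2-methoxy-4-[(triisopropylsilyl)oxy]benzaldehyde
Conditions: TIPSCl, imidazole, DMF, rt
Reagents that add atoms: chlorotriisopropylsilane, CC(C)[Si](Cl)(C(C)C)C(C)C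
Why: Standard imidazole-mediated silylation of a phenol; the bulky TIPS ether is chosen because the para oxygen must stay capped through the sulfonium chemistry (a free para phenoxide would expel dimethyl sulfide) and must survive carbonate, DDQ and buffered Ti(III) before fluoride removes it.

Step 5
Reactants: 9 2-methoxy-4-[(triisopropylsilyl)oxy]benzaldehyde
Product: 10 {2-methoxy-4-[(triisopropylsilyl)oxy]phenyl}methanol
Conditions: NaBH4, THF/EtOH, 0 °C
Reagents that add atoms: none
Why: Borohydride reduction of an aryl aldehyde to the benzylic alcohol, with the aryl silyl ether inert at 0 °C.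

Step 6
Reactants: 10 {2-methoxy-4-[(triisopropylsilyl)oxy]phenyl}methanol
Product: 12 {2-methoxy-4-[(triisopropylsilyl)oxy]benzyl}dimethylsulfonium bromide, via benzyl bromide 11 (not isolated)
Conditions: PBr3, Et2O, 0 °C; aq NaHCO3 wash; then Me2S (excess), acetone, rt
Reagents that add atoms: phosphorus tribromide, BrP(Br)Br; dimethyl sulfide, CSC
Why: Bromination of the activated benzylic alcohol with PBr3 (SN2 on the phosphite ester) gives bromide 11, too labile to store, which S-alkylates dimethyl sulfide (SN2) so that the sulfonium salt precipitates from acetone.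

Step 7
Reactants: 7 5-methoxy-3-[(2-methylbut-3-yn-2-yl)oxy]-2-[(E)-2-nitroethenyl]phenol; 12 {2-methoxy-4-[(triisopropylsilyl)oxy]benzyl}dimethylsulfonium bromide
Product: 15 trans-6-methoxy-2-{2-methoxy-4-[(triisopropylsilyl)oxy]phenyl}-4-[(2-methylbut-3-yn-2-yl)oxy]-3-(nitromethyl)-2,3-dihydrobenzofuran (racemic), via sulfonium benzylide 13 (not isolated), via sulfonium phenoxide betaine 14 (not isolated)
Conditions: Cs2CO3 (2.2 equiv), 12 (1.3 equiv), dry MeCN, 0 °C to rt
Reagents that add atoms: none
Why: This is a formal [4+1] annulation of a sulfonium ylide with an o-hydroxyaryl nitroalkene, a known route to trans-2,3-dihydrobenzofurans: carbonate deprotonates the phenol of 7 and the benzylic position of 12, the semi-stabilised benzylide 13 adds through carbon to the ring-bearing alkene carbon (β to nitro) to form C2–C3 and betaine 14 (its nitro group being held as the nitronate in the basic medium), and the ortho phenoxide then displaces dimethyl sulfide at the benzylic carbon to form O1–C2. The five-membered ring closes by 5-exo-tet SN2 substitution with inversion at the sulfonium-bearing carbon. The two new stereocentres (C2 and C3) are controlled only relative to each other: the diastereomers of 14 can interconvert by reversible deprotonation α to sulfur, and closure through the transition state that keeps the aryl group and CH2NO2 on opposite faces should be faster, giving the trans racemate; no absolute control is needed because both centres are removed in step 8. The step needs ring closure through the phenoxide oxygen in preference to the nitronate (which would give a nitrocyclopropane or an isoxazoline N-oxide), and the well-placed, more nucleophilic ortho phenoxide and the mild carbonate base secure this. It also needs ylide formation at the benzylic carbon rather than at S-methyl, which aryl stabilisation secures. Only one phenol is present in 7, so there is no choice of oxygen, and the tertiary propargyl ether, terminal alkyne and aryl silyl ether should be inert to dry Cs2CO3 at room temperature.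

Step 8
Reactants: 15 trans-6-methoxy-2-{2-methoxy-4-[(triisopropylsilyl)oxy]phenyl}-4-[(2-methylbut-3-yn-2-yl)oxy]-3-(nitromethyl)-2,3-dihydrobenzofuran
Product: 16 6-methoxy-2-{2-methoxy-4-[(triisopropylsilyl)oxy]phenyl}-4-[(2-methylbut-3-yn-2-yl)oxy]-3-(nitromethyl)benzofuran
Conditions: DDQ (1.2 equiv), 1,4-dioxane, 80 °C
Reagents that add atoms: none
Why: DDQ dehydrogenation of a 2-aryl-2,3-dihydrobenzofuran: hydride is abstracted from C2, which is benzylic to the electron-rich aryl ring and α to O1, and loss of the C3 proton aromatises the furan, removing both stereocentres so that any cis isomer converges on the same product; no free phenol is present to compete for the quinone.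

Step 9
Reactants: 16 6-methoxy-2-{2-methoxy-4-[(triisopropylsilyl)oxy]phenyl}-4-[(2-methylbut-3-yn-2-yl)oxy]-3-(nitromethyl)benzofuran
Product: 18 6-methoxy-2-{2-methoxy-4-[(triisopropylsilyl)oxy]phenyl}-4-[(2-methylbut-3-yn-2-yl)oxy]benzofuran-3-carbaldehyde, via potassium nitronate 17 (not isolated)
Conditions: KOt-Bu (1.05 equiv), THF, 0 °C; then aq TiCl3 (4.5 equiv), NH4OAc buffer (pH about 5), 0 °C to rt
Reagents that add atoms: water, O
Why: Reductive Nef reaction: the benzylic nitro group is converted into nitronate 17, which aqueous Ti(III) reduces at nitrogen, and hydrolysis in the acetate buffer releases the non-enolisable aldehyde under conditions that spare the tertiary propargyl ether and the aryl silyl ether.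

Step 10
Reactants: 18 6-methoxy-2-{2-methoxy-4-[(triisopropylsilyl)oxy]phenyl}-4-[(2-methylbut-3-yn-2-yl)oxy]benzofuran-3-carbaldehyde
Product: 19 6-methoxy-2-{2-methoxy-4-[(triisopropylsilyl)oxy]phenyl}-4-[(2-methylbut-3-en-2-yl)oxy]benzofuran-3-carbaldehyde
Conditions: H2 (1 atm), Lindlar catalyst, quinoline, EtOAc, rt
Reagents that add atoms: none
Why: Lindlar semi-hydrogenation: the lead- and quinoline-poisoned palladium reduces the terminal alkyne to the alkene and stops, leaving the aldehyde, the benzofuran and the silyl ether untouched.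

Step 11
Reactants: 19 6-methoxy-2-{2-methoxy-4-[(triisopropylsilyl)oxy]phenyl}-4-[(2-methylbut-3-en-2-yl)oxy]benzofuran-3-carbaldehyde
Product: 21 4-hydroxy-6-methoxy-2-{2-methoxy-4-[(triisopropylsilyl)oxy]phenyl}-5-(3-methylbut-2-en-1-yl)benzofuran-3-carbaldehyde, via ortho-dienone 20 (not isolated)
Conditions: toluene, 110 °C
Reagents that add atoms: none
Why: Aromatic Claisen rearrangement: the [3,3] shift of the 1,1-dimethylallyl aryl ether can reach only C5, because the other ortho position is the ring-fusion carbon C3a, and it delivers the linear 3-methylbut-2-enyl chain; tautomerisation of dienone 20 restores the arene as the C4 phenol.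

Step 12
Reactants: 21 4-hydroxy-6-methoxy-2-{2-methoxy-4-[(triisopropylsilyl)oxy]phenyl}-5-(3-methylbut-2-en-1-yl)benzofuran-3-carbaldehyde
Product: 22 Ebenfuran IV
Conditions: TBAF (1.1 equiv), AcOH (1.1 equiv), THF, 0 °C
Reagents that add atoms: none
Why: Fluoride-induced cleavage of the aryl silyl ether driven by Si–F bond formation; buffering with acetic acid keeps the medium near neutral so that the aldehyde and the prenyl group are left alone.

**Compound list**

1 | 2,4,6-trihydroxybenzaldehyde | O=Cc1c(O)cc(O)cc1O | starting material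
2 | 2,6-dihydroxy-4-methoxybenzaldehyde | O=Cc1c(O)cc(OC)cc1O | intermediate
3 | 3-chloro-3-methylbut-1-yne | C#CC(C)(C)Cl | starting material
4 | 2-hydroxy-4-methoxy-6-[(2-methylbut-3-yn-2-yl)oxy]benzaldehyde | O=Cc1c(O)cc(OC)cc1OC(C)(C)C#C | intermediate
5 | nitromethane | C[N+](=O)[O-] | starting material
6 | 2-(1-hydroxy-2-nitroethyl)-5-methoxy-3-[(2-methylbut-3-yn-2-yl)oxy]phenol (racemic) | OC(C[N+](=O)[O-])c1c(O)cc(OC)cc1OC(C)(C)C#C | intermediate (not isolated)
7 | 5-methoxy-3-[(2-methylbut-3-yn-2-yl)oxy]-2-[(E)-2-nitroethenyl]phenol | O=[N+]([O-])/C=C/c1c(O)cc(OC)cc1OC(C)(C)C#C | intermediate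
8 | 4-hydroxy-2-methoxybenzaldehyde | COc1cc(O)ccc1C=O | starting material
9 | 2-methoxy-4-[(triisopropylsilyl)oxy]benzaldehyde | COc1cc(O[Si](C(C)C)(C(C)C)C(C)C)ccc1C=O | intermediate
10 | {2-methoxy-4-[(triisopropylsilyl)oxy]phenyl}methanol | COc1cc(O[Si](C(C)C)(C(C)C)C(C)C)ccc1CO | intermediate
11 | [4-(bromomethyl)-3-methoxyphenoxy]triisopropylsilane | COc1cc(O[Si](C(C)C)(C(C)C)C(C)C)ccc1CBr | intermediate (not isolated)
12 | {2-methoxy-4-[(triisopropylsilyl)oxy]benzyl}dimethylsulfonium bromide | C[S+](C)Cc1ccc(O[Si](C(C)C)(C(C)C)C(C)C)cc1OC.[Br-] | intermediate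
13 | dimethylsulfonium {2-methoxy-4-[(triisopropylsilyl)oxy]phenyl}methylide | C[S+](C)[CH-]c1ccc(O[Si](C(C)C)(C(C)C)C(C)C)cc1OC | intermediate (not isolated)
14 | 2-{1-(dimethylsulfonio)-1-[2-methoxy-4-(triisopropylsilyloxy)phenyl]-3-nitropropan-2-yl}-5-methoxy-3-[(2-methylbut-3-yn-2-yl)oxy]phenolate (zwitterion; racemic, interconverting diastereomers, configuration not fixed) | C[S+](C)C(c1ccc(O[Si](C(C)C)(C(C)C)C(C)C)cc1OC)C(C[N+](=O)[O-])c1c([O-])cc(OC)cc1OC(C)(C)C#C | intermediate (not isolated)
15 | trans-6-methoxy-2-{2-methoxy-4-[(triisopropylsilyl)oxy]phenyl}-4-[(2-methylbut-3-yn-2-yl)oxy]-3-(nitromethyl)-2,3-dihydrobenzofuran (racemic; 2R,3S enantiomer drawn) | [O-][N+](=O)C[C@H]1[C@H](c2ccc(O[Si](C(C)C)(C(C)C)C(C)C)cc2OC)Oc2cc(OC)cc(OC(C)(C)C#C)c21 | intermediate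
16 | 6-methoxy-2-{2-methoxy-4-[(triisopropylsilyl)oxy]phenyl}-4-[(2-methylbut-3-yn-2-yl)oxy]-3-(nitromethyl)benzofuran | [O-][N+](=O)Cc1c(-c2ccc(O[Si](C(C)C)(C(C)C)C(C)C)cc2OC)oc2cc(OC)cc(OC(C)(C)C#C)c12 | intermediate
17 | potassium nitronate of 16 | [K+].[O-][N+]([O-])=Cc1c(-c2ccc(O[Si](C(C)C)(C(C)C)C(C)C)cc2OC)oc2cc(OC)cc(OC(C)(C)C#C)c12 | intermediate (not isolated)
18 | 6-methoxy-2-{2-methoxy-4-[(triisopropylsilyl)oxy]phenyl}-4-[(2-methylbut-3-yn-2-yl)oxy]benzofuran-3-carbaldehyde | O=Cc1c(-c2ccc(O[Si](C(C)C)(C(C)C)C(C)C)cc2OC)oc2cc(OC)cc(OC(C)(C)C#C)c12 | intermediate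
19 | 6-methoxy-2-{2-methoxy-4-[(triisopropylsilyl)oxy]phenyl}-4-[(2-methylbut-3-en-2-yl)oxy]benzofuran-3-carbaldehyde | O=Cc1c(-c2ccc(O[Si](C(C)C)(C(C)C)C(C)C)cc2OC)oc2cc(OC)cc(OC(C)(C)C=C)c12 | intermediate
20 | 6-methoxy-2-{2-methoxy-4-[(triisopropylsilyl)oxy]phenyl}-5-(3-methylbut-2-en-1-yl)-4-oxo-4,5-dihydrobenzofuran-3-carbaldehyde (racemic at C5) | O=CC1=C(c2ccc(O[Si](C(C)C)(C(C)C)C(C)C)cc2OC)OC2=C1C(=O)C(CC=C(C)C)C(OC)=C2 | intermediate (not isolated)
21 | 4-hydroxy-6-methoxy-2-{2-methoxy-4-[(triisopropylsilyl)oxy]phenyl}-5-(3-methylbut-2-en-1-yl)benzofuran-3-carbaldehyde | O=Cc1c(-c2ccc(O[Si](C(C)C)(C(C)C)C(C)C)cc2OC)oc2cc(OC)c(CC=C(C)C)c(O)c12 | intermediate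
22 | Ebenfuran IV, 4-hydroxy-2-(4-hydroxy-2-methoxyphenyl)-6-methoxy-5-(3-methylbut-2-en-1-yl)benzofuran-3-carbaldehyde (achiral) | COc1cc(O)ccc1-c1oc2cc(OC)c(CC=C(C)C)c(O)c2c1C=O | target

**Totals**

Total step count: 12. Longest linear sequence: 9 steps (steps 1, 2, 3, 7, 8, 9, 10, 11, 12 from 1; the B-ring arm through steps 4, 5, 6 is equally long).

**Steps most likely to fail**

Step 7. The sulfonium salt may be consumed before the benzylide adds. Possible paths are direct O-benzylation of the phenoxide at the benzylic carbon, deprotonation at S-methyl followed by Sommelet–Hauser rearrangement, and base-induced loss of the silyl group with expulsion of dimethyl sulfide. Addition to the phenoxide form of the electron-rich nitroalkene may also be slow. The fallback drops the ylide and builds the furan by O-alkylation and cyclodehydration, setting out from 4 and crude bromide 11. O-Benzylation (K2CO3, DMF, rt) should give 4-methoxy-2-{2-methoxy-4-[(triisopropylsilyl)oxy]benzyloxy}-6-[(2-methylbut-3-yn-2-yl)oxy]benzaldehyde F1. The phosphazene base P4-t-Bu (benzene, rt to 80 °C) should then close the ring by intramolecular aldol condensation of the benzylic carbanion onto the ortho formyl group, giving 6-methoxy-2-{2-methoxy-4-[(triisopropylsilyl)oxy]phenyl}-4-[(2-methylbut-3-yn-2-yl)oxy]benzofuran F2. Vilsmeier–Haack formylation (POCl3, DMF, 0 °C; aq NaOAc) is expected at C3, the enol-ether β-carbon whose σ-complex is stabilised by O1 and the electron-rich 2-aryl group, and comes back to the route at 18.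

Step 9. The reduction may stall at the oxime oxidation level, or the electron-rich benzylic nitronate may ionise with loss of nitrite instead of undergoing clean reductive hydrolysis. The fallback separates reduction from C=N cleavage and sets out from 16. Tin(II) thiolate reduction (SnCl2·2H2O, PhSH, Et3N, MeCN, rt), a known conversion of primary nitro compounds into oximes, should give (E)-6-methoxy-2-{2-methoxy-4-[(triisopropylsilyl)oxy]phenyl}-4-[(2-methylbut-3-yn-2-yl)oxy]benzofuran-3-carbaldehyde oxime F3. Exchange of the oxime with aqueous glyoxylic acid (NaOAc, THF/H2O, rt) then releases the aldehyde without titanium or strong acid and comes back to the route at 18.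

Step 2. The carbonyl-conjugated phenoxide may react sluggishly with the copper intermediate, or alkylation may run on to the bis-ether or onto ring carbon. The fallback postpones the C4 ether to the end and carries both phenols free, setting out from 2.
- Henry condensation with nitromethane (NH4OAc, 80 °C) should give 5-methoxy-2-[(E)-2-nitroethenyl]benzene-1,3-diol F4.
- The same annulation with 12 (Cs2CO3, MeCN), in which either of the two equivalent phenols can close, should give trans-6-methoxy-2-{2-methoxy-4-[(triisopropylsilyl)oxy]phenyl}-3-(nitromethyl)-2,3-dihydrobenzofuran-4-ol F5.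
- DDQ in dioxane should give 6-methoxy-2-{2-methoxy-4-[(triisopropylsilyl)oxy]phenyl}-3-(nitromethyl)benzofuran-4-ol F6.
- The buffered Ti(III) Nef reaction should give 4-hydroxy-6-methoxy-2-{2-methoxy-4-[(triisopropylsilyl)oxy]phenyl}benzofuran-3-carbaldehyde F7.
- Palladium-catalysed Tsuji–Trost O-allylation with methyl 2-methylbut-3-en-2-yl carbonate (Pd(PPh3)4, THF, rt), which delivers the branched tertiary allyl aryl ether, comes back to the route at 19 and makes step 10 unnecessary.

**Further compounds**

F1 | step 7 | 4-methoxy-2-{2-methoxy-4-[(triisopropylsilyl)oxy]benzyloxy}-6-[(2-methylbut-3-yn-2-yl)oxy]benzaldehyde | COc1cc(OCc2ccc(O[Si](C(C)C)(C(C)C)C(C)C)cc2OC)c(C=O)c(OC(C)(C)C#C)c1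
F2 | step 7 | 6-methoxy-2-{2-methoxy-4-[(triisopropylsilyl)oxy]phenyl}-4-[(2-methylbut-3-yn-2-yl)oxy]benzofuran | COc1cc(OC(C)(C)C#C)c2cc(-c3ccc(O[Si](C(C)C)(C(C)C)C(C)C)cc3OC)oc2c1
F3 | step 9 | (E)-6-methoxy-2-{2-methoxy-4-[(triisopropylsilyl)oxy]phenyl}-4-[(2-methylbut-3-yn-2-yl)oxy]benzofuran-3-carbaldehyde oxime | O/N=C/c1c(-c2ccc(O[Si](C(C)C)(C(C)C)C(C)C)cc2OC)oc2cc(OC)cc(OC(C)(C)C#C)c12
F4 | step 2 | 5-methoxy-2-[(E)-2-nitroethenyl]benzene-1,3-diol | O=[N+]([O-])/C=C/c1c(O)cc(OC)cc1O
F5 | step 2 | trans-6-methoxy-2-{2-methoxy-4-[(triisopropylsilyl)oxy]phenyl}-3-(nitromethyl)-2,3-dihydrobenzofuran-4-ol (racemic; 2R,3S enantiomer drawn) | [O-][N+](=O)C[C@H]1[C@H](c2ccc(O[Si](C(C)C)(C(C)C)C(C)C)cc2OC)Oc2cc(OC)cc(O)c21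
F6 | step 2 | 6-methoxy-2-{2-methoxy-4-[(triisopropylsilyl)oxy]phenyl}-3-(nitromethyl)benzofuran-4-ol | [O-][N+](=O)Cc1c(-c2ccc(O[Si](C(C)C)(C(C)C)C(C)C)cc2OC)oc2cc(OC)cc(O)c12
F7 | step 2 | 4-hydroxy-6-methoxy-2-{2-methoxy-4-[(triisopropylsilyl)oxy]phenyl}benzofuran-3-carbaldehyde | O=Cc1c(-c2ccc(O[Si](C(C)C)(C(C)C)C(C)C)cc2OC)oc2cc(OC)cc(O)c12
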